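**Plan**

1. Numbering: ring A is C1–C5 plus C10 (exocyclic CH2 on C4, CH3 on C5); ring B is C5–C10 (CH3 on C8; CH3 and the arylmethyl carbon C15 on C9; H on C10).
2. Retrosynthesis: C4=CH2 (Wittig) and a temporary C6 carbonyl lead back to a 6-oxo-decalin. Ring B is then cut at C8–C9: C9 is quaternary and carries a methyl group, and C8 lies β to C6, so a C9=CH2 alkene and a C6 (E)-propenyl ketone on ring A are the two halves of a hydrogen-atom-transfer radical conjugate cyclisation.
3. Further cuts: C15–aryl (Suzuki coupling at a 2-substituted allyl chloride, chosen because a vinyl metal carrying the methyl benzoate could not be prepared), C5–C6 (aldol) and C9–C10 (conjugate addition). These lead to 2-methylcyclohexenone, 2-bromopropene, crotonaldehyde and methyl vanillate.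
4. Forward: ring A is the purchased enone; both side arms are added in one pot, the arene is coupled, ring B closes in the radical step, C6 is deoxygenated through its enol triflate and C4 is methylenated.
5. Stereochemistry: C10 from the chiral copper catalyst; C5 from aldol trapping anti to the C10 substituent; C8 and C9 from the chair-like, trans-fused transition state of the ring closure.

Key step: step 10

Remark: positions follow the numbering above and β is the face of the C5 methyl group; the carbinol carbon made in the aldol step and the C4 carbinol are temporary stereocentres (both are oxidised later), so the former is left open in the SMILES of the two compounds that carry it.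

**Route**

Step 1
Reactants: 1 2-methylcyclohex-2-en-1-one; 2 2-bromopropene; 3 (E)-but-2-enal (crotonaldehyde)
Product: 7 (2R,3S)-2-[(2E)-1-hydroxybut-2-en-1-yl]-2-methyl-3-(prop-1-en-2-yl)cyclohexan-1-one (both carbinol epimers), via prop-1-en-2-yllithium 4 (not isolated), via dimethyl(prop-1-en-2-yl)aluminium 5 (not isolated), via dimethylaluminium enolate 6 (not isolated)
Conditions: 2, t-BuLi (2 equiv), Et2O, −78 °C; Me2AlCl, −78 → −30 °C; 1, CuTC (10 mol %), BINOL-derived phosphoramidite L* (11 mol %, enantiomer that gives 10α-H), −30 °C; 3, −78 °C; aq. Rochelle salt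
Reagents that add atoms: none
Why: Copper-catalysed asymmetric conjugate addition of an alkenylalane to a 2-substituted cyclic enone with aldol trapping of the aluminium enolate; the ligand sets C10, and crotonaldehyde should attack the tetrasubstituted enolate at C5 anti to the new propenyl group, so the C5 methyl ends cis to it.

Step 2
Reactants: 7 (2R,3S)-2-[(2E)-1-hydroxybut-2-en-1-yl]-2-methyl-3-(prop-1-en-2-yl)cyclohexan-1-one
Product: 8 (1S,2S,3S)-2-[(2E)-1-hydroxybut-2-en-1-yl]-2-methyl-3-(prop-1-en-2-yl)cyclohexan-1-ol (both carbinol epimers)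
Conditions: NaBH4, MeOH, −20 → 0 °C
Reagents that add atoms: none
Why: Borohydride reduction of the ring ketone, with hydride expected to enter axially on the face opposite the axial C5 methyl to give the equatorial 4β-alcohol (a temporary centre), the allylic alcohol being unaffected.

Step 3
Reactants: 8 (1S,2S,3S)-2-[(2E)-1-hydroxybut-2-en-1-yl]-2-methyl-3-(prop-1-en-2-yl)cyclohexan-1-ol
Product: 9 (2E)-1-[(1S,2S,6S)-2-hydroxy-1-methyl-6-(prop-1-en-2-yl)cyclohexyl]but-2-en-1-one
Conditions: MnO2 (activated, excess), CH2Cl2, rt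
Reagents that add atoms: none
Why: Chemoselective allylic oxidation with manganese dioxide converts only the allylic carbinol into the (E)-propenyl ketone and merges both carbinol epimers, while the saturated C4 alcohol stays.

Step 4
Reactants: 9 (2E)-1-[(1S,2S,6S)-2-hydroxy-1-methyl-6-(prop-1-en-2-yl)cyclohexyl]but-2-en-1-one
Product: 10 (2E)-1-[(1S,2S,6S)-2-(tert-butyldimethylsilyloxy)-1-methyl-6-(prop-1-en-2-yl)cyclohexyl]but-2-en-1-one
Conditions: TBSOTf, 2,6-lutidine, CH2Cl2, −78 → 0 °C
Reagents that add atoms: tert-butyldimethylsilyl trifluoromethanesulfonate, CC(C)(C)[Si](C)(C)OS(=O)(=O)C(F)(F)F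
Why: Silylation of the hindered secondary alcohol with the silyl triflate closes the retro-aldol pathway of the β-hydroxy ketone before the basic and radical steps.

Step 5
Reactants: 10 (2E)-1-[(1S,2S,6S)-2-(tert-butyldimethylsilyloxy)-1-methyl-6-(prop-1-en-2-yl)cyclohexyl]but-2-en-1-one
Product: 11 (2E)-1-[(1S,2S,6R)-2-(tert-butyldimethylsilyloxy)-6-(3-chloroprop-1-en-2-yl)-1-methylcyclohexyl]but-2-en-1-one
Conditions: NaOCl (aq., 1.2 equiv), CeCl3·7H2O, CH2Cl2/H2O, 0 °C
Reagents that add atoms: sodium hypochlorite, [Na+].[O-]Cl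
Why: Ene-type allylic chlorination by hypochlorous acid, in which Cl+ adds to the terminal CH2 of the electron-rich isopropenyl group and a proton leaves from its methyl group, while the electron-poor enone double bond should not react.

Step 6
Reactants: 12 methyl 4-hydroxy-3-methoxybenzoate (methyl vanillate)
Product: 13 methyl 3-bromo-4-hydroxy-5-methoxybenzoate
Conditions: Br2, AcOH, rt
Reagents that add atoms: bromine, BrBr
Why: Electrophilic aromatic bromination at the only free position ortho to the phenol (the para position holds the ester).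

Step 7
Reactants: 13 methyl 3-bromo-4-hydroxy-5-methoxybenzoate
Product: 14 methyl 3-bromo-5-methoxy-4-(methoxymethoxy)benzoate
Conditions: MOMCl, i-Pr2NEt, CH2Cl2, 0 °C → rt
Reagents that add atoms: chloromethyl methyl ether, COCCl
Why: O-Alkylation of the phenol (Williamson type) gives an acetal that tolerates base, hydride, radical and ylide chemistry.

Step 8
Reactants: 14 methyl 3-bromo-5-methoxy-4-(methoxymethoxy)benzoate
Product: 15 methyl 3-methoxy-4-(methoxymethoxy)-5-(4,4,5,5-tetramethyl-1,3,2-dioxaborolan-2-yl)benzoate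
Conditions: B2pin2, PdCl2(dppf) (5 mol %), KOAc, 1,4-dioxane, 90 °C
Reagents that add atoms: bis(pinacolato)diboron, CC1(C)OB(OC1(C)C)B1OC(C)(C)C(C)(C)O1
Why: Miyaura borylation of the aryl bromide, to which the ester and the acetal are inert.

Step 9
Reactants: 11 (2E)-1-[(1S,2S,6R)-2-(tert-butyldimethylsilyloxy)-6-(3-chloroprop-1-en-2-yl)-1-methylcyclohexyl]but-2-en-1-one; 15 methyl 3-methoxy-4-(methoxymethoxy)-5-(4,4,5,5-tetramethyl-1,3,2-dioxaborolan-2-yl)benzoate
Product: 16 methyl 3-{2-[(1S,2S,3S)-2-[(2E)-but-2-enoyl]-3-(tert-butyldimethylsilyloxy)-2-methylcyclohexyl]prop-2-en-1-yl}-5-methoxy-4-(methoxymethoxy)benzoate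
Conditions: Pd(PPh3)4 (5 mol %), K2CO3, THF/H2O, 60 °C
Reagents that add atoms: none
Why: Suzuki–Miyaura coupling through a π-allylpalladium intermediate whose two CH2 termini are equivalent (2-substituted allyl), so only one constitution can form, and the carbonate base should spare the silylated β-oxy ketone and the ester.

Step 10
Reactants: 16 methyl 3-{2-[(1S,2S,3S)-2-[(2E)-but-2-enoyl]-3-(tert-butyldimethylsilyloxy)-2-methylcyclohexyl]prop-2-en-1-yl}-5-methoxy-4-(methoxymethoxy)benzoate
Product: 17 methyl 3-{[4β-(tert-butyldimethylsilyloxy)-5β,8β,9β-trimethyl-6-oxo-trans-decalin-9α-yl]methyl}-5-methoxy-4-(methoxymethoxy)benzoate (10α-H)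
Conditions: Fe(acac)3 (30 mol %), PhSiH3 (2.5 equiv), EtOH/(CH2OH)2 5:1, 60 °C, degassed, 0.02 M
Reagents that add atoms: none
Why: An iron hydride formed from Fe(acac)3 and PhSiH3 transfers a hydrogen atom to the CH2 terminus of the 1,1-disubstituted alkene, which makes the C9 methyl group and the nucleophilic tertiary C9 radical; this adds to C8, the β-carbon of the (E)-propenyl ketone, and the C7 α-keto radical is reduced and protonated by ethanol (the intramolecular form of the iron-hydride reductive olefin–enone coupling, a Giese-type addition). Ring B closes 6-endo-trig because C8 is the polarity-matched site, whereas 5-exo attack at C7 would be mismatched and give an unstabilised radical. The fusion is trans because C9 and C6 are already trans-diequatorial on ring A (C5 methyl axial β, H-10 axial α), which leaves a chair-like transition state as the unstrained path. At C9 the larger arylmethyl arm should take the pseudo-equatorial site beside C1H2 and the new methyl the pseudo-axial β site, away from the quaternary C5; at C8 the E-geometry places the enone methyl pseudo-equatorial (8β). The step needs hydrogen-atom transfer to the electron-rich alkene only and face control at both new centres; the first is secured by the electron-poor nature of the enone and the second by the trans-disubstituted ring A, the E-enone and the size of the arylmethyl arm.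

Step 11
Reactants: 17 methyl 3-{[4β-(tert-butyldimethylsilyloxy)-5β,8β,9β-trimethyl-6-oxo-trans-decalin-9α-yl]methyl}-5-methoxy-4-(methoxymethoxy)benzoate
Product: 19 methyl 3-{[4β-(tert-butyldimethylsilyloxy)-5β,8β,9β-trimethyl-6-(trifluoromethanesulfonyloxy)-trans-decal-6-en-9α-yl]methyl}-5-methoxy-4-(methoxymethoxy)benzoate, via potassium enolate 18 (not isolated)
Conditions: KHMDS, THF, −78 °C; PhNTf2, −78 → 0 °C
Reagents that add atoms: N-phenylbis(trifluoromethanesulfonimide), O=S(=O)(N(c1ccccc1)S(=O)(=O)C(F)(F)F)C(F)(F)F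
Why: Enol triflate formation; deprotonation can occur only at C7 because C5 is quaternary, and this route avoids a C6 alkoxide next to the C4 silyl ether, which could otherwise accept the silyl group.

Step 12
Reactants: 19 methyl 3-{[4β-(tert-butyldimethylsilyloxy)-5β,8β,9β-trimethyl-6-(trifluoromethanesulfonyloxy)-trans-decal-6-en-9α-yl]methyl}-5-methoxy-4-(methoxymethoxy)benzoate
Product: 20 methyl 3-{[4β-(tert-butyldimethylsilyloxy)-5β,8β,9β-trimethyl-trans-decal-6-en-9α-yl]methyl}-5-methoxy-4-(methoxymethoxy)benzoate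
Conditions: Pd(OAc)2 (5 mol %), PPh3 (10 mol %), HCO2H, n-Bu3N, DMF, 60 °C
Reagents that add atoms: none
Why: Palladium-catalysed formate reduction of the enol triflate (oxidative addition, formate exchange, loss of CO2, reductive elimination) replaces C–O by C–H.

Step 13
Reactants: 20 methyl 3-{[4β-(tert-butyldimethylsilyloxy)-5β,8β,9β-trimethyl-trans-decal-6-en-9α-yl]methyl}-5-methoxy-4-(methoxymethoxy)benzoate
Product: 21 methyl 3-{[4β-(tert-butyldimethylsilyloxy)-5β,8β,9β-trimethyl-trans-decalin-9α-yl]methyl}-5-methoxy-4-(methoxymethoxy)benzoate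
Conditions: H2 (1 atm), 10% Pd/C, EtOAc, rt
Reagents that add atoms: none
Why: Catalytic hydrogenation of the only C=C bond, a cis-disubstituted ring alkene; C6 and C7 become CH2, so no stereocentre arises, and the acetal, ester and silyl ether are stable.

Step 14
Reactants: 21 methyl 3-{[4β-(tert-butyldimethylsilyloxy)-5β,8β,9β-trimethyl-trans-decalin-9α-yl]methyl}-5-methoxy-4-(methoxymethoxy)benzoate
Product: 22 methyl 3-{[4β-hydroxy-5β,8β,9β-trimethyl-trans-decalin-9α-yl]methyl}-5-methoxy-4-(methoxymethoxy)benzoate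
Conditions: HF·pyridine, pyridine, THF, 0 → 40 °C
Reagents that add atoms: none
Why: Fluoride-mediated desilylation under buffered conditions frees the hindered C4 alcohol and should leave the aryl MOM ether and the methyl ester intact.

Step 15
Reactants: 22 methyl 3-{[4β-hydroxy-5β,8β,9β-trimethyl-trans-decalin-9α-yl]methyl}-5-methoxy-4-(methoxymethoxy)benzoate
Product: 23 methyl 3-{[5β,8β,9β-trimethyl-4-oxo-trans-decalin-9α-yl]methyl}-5-methoxy-4-(methoxymethoxy)benzoate
Conditions: Dess–Martin periodinane, NaHCO3, CH2Cl2, rt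
Reagents that add atoms: none
Why: Dess–Martin oxidation of the secondary alcohol to the C4 ketone; C5 is quaternary, so nothing can epimerise, and the phenol is still masked.

Step 16
Reactants: 23 methyl 3-{[5β,8β,9β-trimethyl-4-oxo-trans-decalin-9α-yl]methyl}-5-methoxy-4-(methoxymethoxy)benzoate
Product: 24 polyfibrospongol A methoxymethyl ether (4-methylidene compound)
Conditions: Ph3PCH3Br (5 equiv), KOt-Bu (4.5 equiv), THF, 0 °C → reflux
Reagents that add atoms: methyltriphenylphosphonium bromide, C[P+](c1ccccc1)(c1ccccc1)c1ccccc1.[Br-]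
Why: Wittig methylenation; excess ylide with no free base should add to the hindered C4 ketone on heating, while the aryl methyl ester is far less electrophilic towards it.

Step 17
Reactants: 24 polyfibrospongol A methoxymethyl ether
Product: 25 polyfibrospongol A
Conditions: HCl (1.25 M in MeOH), MeOH, 0 °C → rt
Reagents that add atoms: none
Why: Acid-catalysed acetal exchange removes the phenolic MOM group under conditions expected to be too mild to protonate the 1,1-disubstituted alkene.

**Compound list**

1 | 2-methylcyclohex-2-en-1-one | CC1=CCCCC1=O | starting material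
2 | 2-bromopropene | CC(Br)=C | starting material
3 | (E)-but-2-enal (crotonaldehyde) | C/C=C/C=O | starting material
4 | prop-1-en-2-yllithium | [Li]C(C)=C | intermediate
5 | dimethyl(prop-1-en-2-yl)aluminium | C[Al](C)C(C)=C | intermediate
6 | dimethyl{[(3S)-2-methyl-3-(prop-1-en-2-yl)cyclohex-1-en-1-yl]oxy}aluminium | C[Al](C)OC1=C(C)[C@H](C(C)=C)CCC1 | intermediate
7 | (2R,3S)-2-[(2E)-1-hydroxybut-2-en-1-yl]-2-methyl-3-(prop-1-en-2-yl)cyclohexan-1-one, both carbinol epimers | C/C=C/C(O)[C@]1(C)C(=O)CCC[C@H]1C(C)=C | intermediate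
8 | (1S,2S,3S)-2-[(2E)-1-hydroxybut-2-en-1-yl]-2-methyl-3-(prop-1-en-2-yl)cyclohexan-1-ol, both carbinol epimers | C/C=C/C(O)[C@]1(C)[C@@H](O)CCC[C@H]1C(C)=C | intermediate
9 | (2E)-1-[(1S,2S,6S)-2-hydroxy-1-methyl-6-(prop-1-en-2-yl)cyclohexyl]but-2-en-1-one | C/C=C/C(=O)[C@]1(C)[C@@H](O)CCC[C@H]1C(C)=C | intermediate
10 | (2E)-1-[(1S,2S,6S)-2-(tert-butyldimethylsilyloxy)-1-methyl-6-(prop-1-en-2-yl)cyclohexyl]but-2-en-1-one | C/C=C/C(=O)[C@]1(C)[C@@H](O[Si](C)(C)C(C)(C)C)CCC[C@H]1C(C)=C | intermediate
11 | (2E)-1-[(1S,2S,6R)-2-(tert-butyldimethylsilyloxy)-6-(3-chloroprop-1-en-2-yl)-1-methylcyclohexyl]but-2-en-1-one | C/C=C/C(=O)[C@]1(C)[C@@H](O[Si](C)(C)C(C)(C)C)CCC[C@H]1C(=C)CCl | intermediate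
12 | methyl 4-hydroxy-3-methoxybenzoate (methyl vanillate) | COC(=O)c1ccc(O)c(OC)c1 | starting material
13 | methyl 3-bromo-4-hydroxy-5-methoxybenzoate | COC(=O)c1cc(Br)c(O)c(OC)c1 | intermediate
14 | methyl 3-bromo-5-methoxy-4-(methoxymethoxy)benzoate | COC(=O)c1cc(Br)c(OCOC)c(OC)c1 | intermediate
15 | methyl 3-methoxy-4-(methoxymethoxy)-5-(4,4,5,5-tetramethyl-1,3,2-dioxaborolan-2-yl)benzoate | COC(=O)c1cc(OC)c(OCOC)c(B2OC(C)(C)C(C)(C)O2)c1 | intermediate
16 | methyl 3-{2-[(1S,2S,3S)-2-[(2E)-but-2-enoyl]-3-(tert-butyldimethylsilyloxy)-2-methylcyclohexyl]prop-2-en-1-yl}-5-methoxy-4-(methoxymethoxy)benzoate (ring-A enone with C9=CH2) | C/C=C/C(=O)[C@]1(C)[C@@H](O[Si](C)(C)C(C)(C)C)CCC[C@H]1C(=C)Cc1cc(C(=O)OC)cc(OC)c1OCOC | intermediate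
17 | methyl 3-{[4β-(tert-butyldimethylsilyloxy)-5β,8β,9β-trimethyl-6-oxo-trans-decalin-9α-yl]methyl}-5-methoxy-4-(methoxymethoxy)benzoate (10α-H) | CC(C)(C)[Si](C)(C)O[C@H]1CCC[C@H]2[C@](C)(Cc3cc(C(=O)OC)cc(OC)c3OCOC)[C@@H](C)CC(=O)[C@]12C | intermediate
18 | potassium C6 enolate of 17 (C6=C7) | CC(C)(C)[Si](C)(C)O[C@H]1CCC[C@H]2[C@](C)(Cc3cc(C(=O)OC)cc(OC)c3OCOC)[C@@H](C)C=C([O-])[C@]12C.[K+] | intermediate
19 | C6 enol triflate: methyl 3-{[4β-(tert-butyldimethylsilyloxy)-5β,8β,9β-trimethyl-6-(trifluoromethanesulfonyloxy)-trans-decal-6-en-9α-yl]methyl}-5-methoxy-4-(methoxymethoxy)benzoate | CC(C)(C)[Si](C)(C)O[C@H]1CCC[C@H]2[C@](C)(Cc3cc(C(=O)OC)cc(OC)c3OCOC)[C@@H](C)C=C(OS(=O)(=O)C(F)(F)F)[C@]12C | intermediate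
20 | Δ6-alkene: methyl 3-{[4β-(tert-butyldimethylsilyloxy)-5β,8β,9β-trimethyl-trans-decal-6-en-9α-yl]methyl}-5-methoxy-4-(methoxymethoxy)benzoate | CC(C)(C)[Si](C)(C)O[C@H]1CCC[C@H]2[C@](C)(Cc3cc(C(=O)OC)cc(OC)c3OCOC)[C@@H](C)C=C[C@]12C | intermediate
21 | methyl 3-{[4β-(tert-butyldimethylsilyloxy)-5β,8β,9β-trimethyl-trans-decalin-9α-yl]methyl}-5-methoxy-4-(methoxymethoxy)benzoate | CC(C)(C)[Si](C)(C)O[C@H]1CCC[C@H]2[C@](C)(Cc3cc(C(=O)OC)cc(OC)c3OCOC)[C@@H](C)CC[C@]12C | intermediate
22 | methyl 3-{[4β-hydroxy-5β,8β,9β-trimethyl-trans-decalin-9α-yl]methyl}-5-methoxy-4-(methoxymethoxy)benzoate | O[C@H]1CCC[C@H]2[C@](C)(Cc3cc(C(=O)OC)cc(OC)c3OCOC)[C@@H](C)CC[C@]12C | intermediate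
23 | methyl 3-{[5β,8β,9β-trimethyl-4-oxo-trans-decalin-9α-yl]methyl}-5-methoxy-4-(methoxymethoxy)benzoate | O=C1CCC[C@H]2[C@](C)(Cc3cc(C(=O)OC)cc(OC)c3OCOC)[C@@H](C)CC[C@]12C | intermediate
24 | polyfibrospongol A methoxymethyl ether | C=C1CCC[C@H]2[C@](C)(Cc3cc(C(=O)OC)cc(OC)c3OCOC)[C@@H](C)CC[C@]12C | intermediate
25 | polyfibrospongol A | C=C1CCC[C@H]2[C@](C)(Cc3cc(C(=O)OC)cc(OC)c3O)[C@@H](C)CC[C@]12C | target

**Step count and risks**

Total step count: 17. Longest linear sequence: 14 steps (steps 1–5 and 9–17, from 2-methylcyclohex-2-en-1-one); the arene branch (steps 6–8) joins at step 9.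

Steps most likely to fail:

Step 10. The ring closure may pass partly through a boat-like arrangement of the enone, so that the radical attacks the other face of C8 and the C8 configuration is eroded. The fallback sets out from 17 (as the mixture of C8 epimers) and comes back to 17. The ketone is deprotonated at C7 (LDA, THF, −78 °C) and dehydrogenated in the same flask with N-tert-butylbenzenesulfinimidoyl chloride to the Δ7-enone F1, in which C8 is planar. Hydrogenation over Pd/C, expected from the α face opposite the axial C5 and C9 methyl groups, should then return 17 as the 8β-methyl isomer. A wrong configuration at C9 cannot be corrected in this way.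

Step 1. Transfer of the α-branched alkenyl group to the α-methyl enone may be slow and poorly face-selective, giving low enantiomeric purity at C10. The fallback sets out from alane 5 and comes back at 7; it builds the quaternary centre in two enolate events. Alane 5 is added under the same copper catalysis to cyclohex-2-enone, the unhindered parent acceptor, and the enolate is trapped with TMSCl to give (R)-trimethyl{[3-(prop-1-en-2-yl)cyclohex-1-en-1-yl]oxy}silane F2. MeLi followed by MeI converts this regiospecifically into (2S,3R)-2-methyl-3-(prop-1-en-2-yl)cyclohexan-1-one F3. TMSCl/NaI/Et3N in MeCN gives the more substituted silyl enol ether, (S)-trimethyl{[2-methyl-3-(prop-1-en-2-yl)cyclohex-1-en-1-yl]oxy}silane F4. A Mukaiyama aldol addition of F4 to crotonaldehyde 3 (BF3·OEt2, CH2Cl2, −78 °C), again anti to the propenyl group, gives 7.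

Step 5. The chloronium intermediate may lose the C10 proton instead of a methyl proton (giving the tetrasubstituted alkene), or a second chlorination may follow. The fallback sets out from 10 and comes back at 16. Allylic hydroxylation with SeO2 (cat.) and t-BuOOH in CH2Cl2 proceeds by an ene reaction and [2,3]-shift that return the double bond to its place, and gives the allylic alcohol (2E)-1-[(1S,2S,6S)-2-(tert-butyldimethylsilyloxy)-6-(3-hydroxyprop-1-en-2-yl)-1-methylcyclohexyl]but-2-en-1-one F5. Methyl chloroformate and pyridine convert it into the allyl methyl carbonate F6. Palladium-catalysed coupling of F6 with boronate 15 (Pd(PPh3)4, THF, 60 °C), in which the carbonate supplies the methoxide that activates boron, gives 16.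

**Further compounds**

F1 | step 10 | methyl 3-{[4β-(tert-butyldimethylsilyloxy)-5β,8,9β-trimethyl-6-oxo-trans-decal-7-en-9α-yl]methyl}-5-methoxy-4-(methoxymethoxy)benzoate | CC(C)(C)[Si](C)(C)O[C@H]1CCC[C@H]2[C@](C)(Cc3cc(C(=O)OC)cc(OC)c3OCOC)C(C)=CC(=O)[C@]12C
F2 | step 1 | (R)-trimethyl{[3-(prop-1-en-2-yl)cyclohex-1-en-1-yl]oxy}silane | C[Si](C)(C)OC1=C[C@H](C(C)=C)CCC1
F3 | step 1 | (2S,3R)-2-methyl-3-(prop-1-en-2-yl)cyclohexan-1-one | C[C@@H]1C(=O)CCC[C@H]1C(C)=C
F4 | step 1 | (S)-trimethyl{[2-methyl-3-(prop-1-en-2-yl)cyclohex-1-en-1-yl]oxy}silane | C[Si](C)(C)OC1=C(C)[C@H](C(C)=C)CCC1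
F5 | step 5 | (2E)-1-[(1S,2S,6S)-2-(tert-butyldimethylsilyloxy)-6-(3-hydroxyprop-1-en-2-yl)-1-methylcyclohexyl]but-2-en-1-one | C/C=C/C(=O)[C@]1(C)[C@@H](O[Si](C)(C)C(C)(C)C)CCC[C@H]1C(=C)CO
F6 | step 5 | 2-[(1S,2S,3S)-2-[(2E)-but-2-enoyl]-3-(tert-butyldimethylsilyloxy)-2-methylcyclohexyl]prop-2-en-1-yl methyl carbonate | C/C=C/C(=O)[C@]1(C)[C@@H](O[Si](C)(C)C(C)(C)C)CCC[C@H]1C(=C)COC(=O)OC
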